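The 1,2-dioxane (ring numbering O1–O2–C3–C4–C5–C6) is cut so that its fully substituted peroxide carbon C6 and the adjacent ring methylene C5 return to a 1,1-disubstituted alkene, while C4 (with its ethyl group) and C3 return to butanal. One aerobic organocatalytic operation joins three components: the enamine radical cation of butanal adds through C4 to the terminal CH2 of a chiral triene, the tertiary C6 radical captures O2, and the hydroperoxide closes onto the aldehyde. The resulting 1,2-dioxan-3-ol later accepts the acetate arm at its anomeric carbon. The precursor is an open-chain C15 triene hydrocarbon carrying no oxygen at all.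

Key step: step 7

Remark: step 7 creates C6 from a free tertiary radical without control, so 16, 17 and 18 are drawn as the 6R series but travel together with their 6S epimers until the separation in step 9.

Step 1
Reactants: 1 2-bromobut-1-ene; 2 3-bromo-1-(trimethylsilyl)prop-1-yne
Product: 4 trimethyl(4-methylidenehex-1-yn-1-yl)silane, via but-1-en-2-ylmagnesium bromide 3 (not isolated)
Conditions: Mg, THF, 40 °C; then 2, CuBr·SMe2 (5 mol%), THF, −20 °C → rt
Reagents that add atoms: none
Why: Copper-catalysed coupling of an alkenyl Grignard reagent with a propargylic bromide, in which the bulky silyl cap should steer substitution to the propargylic carbon (SN2) and away from the allenyl (SN2') terminus.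

Step 2
Reactants: 4 trimethyl(4-methylidenehex-1-yn-1-yl)silane
Product: 5 2-ethylpent-1-en-4-yne
Conditions: K2CO3 (0.2 equiv), MeOH, rt; product carried on as a dried pentane/CH2Cl2 solution
Reagents that add atoms: none
Why: Mild methanolysis of the alkynyl C–Si bond (protodesilylation) should leave the skipped ene–yne untouched.

Step 3
Reactants: 5 2-ethylpent-1-en-4-yne
Product: 7 (1E)-4-ethyl-1-iodo-2-methylpenta-1,4-diene, via alkenylalane 6 (not isolated)
Conditions: AlMe3 (2 equiv), Cp2ZrCl2 (0.25 equiv), CH2Cl2, 0 °C → rt; then I2, THF, −30 °C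
Reagents that add atoms: trimethylaluminium C[Al](C)C; iodine II
Why: Zirconium-catalysed methylalumination (Negishi carboalumination) adds Me and Al syn with Al on the terminal carbon, and iodinolysis with retention should give the (E)-iodide while the 1,1-disubstituted alkene stays inert.

Step 4
Reactants: 8 (2E)-pent-2-enal
Product: 9 (3R,4E)-hept-4-en-3-ol
Conditions: Et2Zn (1.5 equiv), (2R)-(+)-3-exo-(dimethylamino)isoborneol (5 mol%), toluene, 0 °C; aq. NH4Cl
Reagents that add atoms: diethylzinc CC[Zn]CC
Why: Amino-alcohol-catalysed enantioselective addition of diethylzinc to an enal, in which the (2R)-ligand is expected to give the (R)-carbinol, the mirror image of the established outcome of the (2S)-ligand with aryl and alkenyl aldehydes.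

Step 5
Reactants: 9 (3R,4E)-hept-4-en-3-ol
Product: 10 (3R,4E)-hept-4-en-3-yl pyridine-2-carboxylate
Conditions: picolinic acid, DCC, DMAP (cat.), CH2Cl2, rt
Reagents that add atoms: pyridine-2-carboxylic acid OC(=O)c1ccccn1
Why: Steglich esterification installs the picolinoxy leaving group needed for chelation-activated, γ-selective allylic substitution without touching the stereocenter.

Step 6
Reactants: 7 (1E)-4-ethyl-1-iodo-2-methylpenta-1,4-diene; 10 (3R,4E)-hept-4-en-3-yl pyridine-2-carboxylate
Product: 14 (4E,6R,7E)-2,6-diethyl-4-methyldeca-1,4,7-triene, via alkenyllithium 11 (not isolated), via alkenylmagnesium bromide 12 (not isolated), via alkenylcopper 13 (not isolated)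
Conditions: 7, t-BuLi (2 equiv), Et2O, −78 °C; MgBr2·OEt2; CuBr·SMe2, THF, −60 °C; then 10, −60 → −30 °C; aq. NH4Cl
Reagents that add atoms: none
Why: Stereoretentive iodine–lithium exchange and transmetalation give an alkenylcopper reagent that should substitute the picolinate anti-SN2' with 1,3-chirality transfer, attack anti to the leaving group in the conformer whose carbinol H eclipses the alkene turning the (R)-carbinol into the (R)-bis-allylic stereocenter and a new (E)-alkene.

Step 7
Reactants: 14 (4E,6R,7E)-2,6-diethyl-4-methyldeca-1,4,7-triene; 15 butanal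
Product: 17 (3RS,4R,6R)-4,6-diethyl-6-[(2E,4R,5E)-4-ethyl-2-methylocta-2,5-dien-1-yl]-1,2-dioxan-3-ol, via open-chain hydroperoxy aldehyde 16 (not isolated)
Conditions: 15 (3 equiv, slow addition), (2S,5S)-5-benzyl-2-tert-butyl-3-methylimidazolidin-4-one·CF3CO2H (20 mol%), (NH4)2Ce(NO3)6 (20 mol%), O2 (1 atm), NaHCO3, H2O (2 equiv), DME, −20 °C
Reagents that add atoms: dioxygen O=O
Why: Proposed new method: condensation of 15 with the imidazolidinone gives an (E)-enamine that tetravalent cerium oxidises to a 3π-electron radical cation; this electrophilic radical adds through C4 to the unhindered terminal CH2 (C5) of 14, the tertiary C6 radical is captured by O2 (forming C6–O1), and the peroxyl radical is reduced to the hydroperoxide by a further enamine molecule or by trivalent cerium, so the oxidant is regenerated and only catalytic cerium is needed. The closest known reaction types are the organo-SOMO carbo-oxidation of styrenes (same radical cation, comparable alkene nucleophilicity) and the manganese- or cerium-catalysed aerobic [2+2+2] peroxycyclisation of 1,3-dicarbonyl compounds with alkenes to 1,2-dioxan-3-ols. After hydrolysis of the iminium ion the ring closes by reversible 6-exo-trig addition of the hydroperoxide oxygen to the aldehyde carbon. C4 is set by the catalyst, whose benzyl group shields the Re face of the enamine carbon so that the alkene is attacked from the Si face (4R); C6 arises from a free radical without control, so both C6 epimers are expected and are separated after step 9, and C3 is an inconsequential anomeric mixture. The step needs chemoselectivity for the 1,1-disubstituted alkene over the trisubstituted alkene (its attacking terminus is flanked by the branched allylic carbon) and the 1,2-disubstituted alkene (only a secondary radical), and it needs the radical cation to meet the alkene before O2; π-radical cations react sluggishly with triplet O2, and slow addition of 15 keeps free aldehyde low to suppress autoxidation.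

Step 8
Reactants: 17 (3RS,4R,6R)-4,6-diethyl-6-[(2E,4R,5E)-4-ethyl-2-methylocta-2,5-dien-1-yl]-1,2-dioxan-3-ol
Product: 18 (3RS,4R,6R)-4,6-diethyl-6-[(2E,4R,5E)-4-ethyl-2-methylocta-2,5-dien-1-yl]-3-methoxy-1,2-dioxane
Conditions: MeOH, PPTS (cat.), 4 Å MS, 0 °C → rt
Reagents that add atoms: methanol CO
Why: Acid-catalysed exchange of the peroxy-hemiacetal hydroxyl for methoxy (Fischer-type acetalisation) should give the stable cyclic peroxyacetal that serves as peroxycarbenium precursor, leaving C4 and C6 untouched.

Step 9
Reactants: 18 (3RS,4R,6R)-4,6-diethyl-6-[(2E,4R,5E)-4-ethyl-2-methylocta-2,5-dien-1-yl]-3-methoxy-1,2-dioxane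
Product: 19 methyl 2-[(3R,4R,6R)-4,6-diethyl-6-[(2E,4R,5E)-4-ethyl-2-methylocta-2,5-dien-1-yl]-1,2-dioxan-3-yl]acetate
Conditions: CH2=C(OMe)OTBS (3 equiv), TMSOTf (0.3 equiv), CH2Cl2, −78 °C; then preparative HPLC to remove the 6S epimer
Reagents that add atoms: 1-(tert-butyldimethylsilyloxy)-1-methoxyethene C=C(OC)O[Si](C)(C)C(C)(C)C
Why: Lewis-acid ionisation gives a cyclic peroxycarbenium ion that the silyl ketene acetal traps (Mukaiyama-type addition), and because the half-chair is locked with C4-ethyl pseudo-equatorial (the other half-chair would place C4-ethyl and a C6 substituent syn-diaxial), the stereoelectronically preferred axial attack should set C3 as R, cis to C4-ethyl.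

Compound list
1 | 2-bromobut-1-ene | C=C(Br)CC | starting material
2 | 3-bromo-1-(trimethylsilyl)prop-1-yne | C[Si](C)(C)C#CCBr | starting material
3 | but-1-en-2-ylmagnesium bromide | C=C(CC)[Mg]Br | intermediate
4 | trimethyl(4-methylidenehex-1-yn-1-yl)silane | C[Si](C)(C)C#CCC(=C)CC | intermediate
5 | 2-ethylpent-1-en-4-yne | C#CCC(=C)CC | intermediate
6 | [(1E)-4-ethyl-2-methylpenta-1,4-dien-1-yl]dimethylalumane | C[Al](C)/C=C(\C)CC(=C)CC | intermediate
7 | (1E)-4-ethyl-1-iodo-2-methylpenta-1,4-diene | I/C=C(\C)CC(=C)CC | intermediate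
8 | (2E)-pent-2-enal | CC/C=C/C=O | starting material
9 | (3R,4E)-hept-4-en-3-ol | CC[C@@H](O)/C=C/CC | intermediate
10 | (3R,4E)-hept-4-en-3-yl pyridine-2-carboxylate | CC[C@@H](OC(=O)c1ccccn1)/C=C/CC | intermediate
11 | [(1E)-4-ethyl-2-methylpenta-1,4-dien-1-yl]lithium | [Li]/C=C(\C)CC(=C)CC | intermediate
12 | bromo[(1E)-4-ethyl-2-methylpenta-1,4-dien-1-yl]magnesium | Br[Mg]/C=C(\C)CC(=C)CC | intermediate
13 | [(1E)-4-ethyl-2-methylpenta-1,4-dien-1-yl]copper | [Cu]/C=C(\C)CC(=C)CC | intermediate
14 | (4E,6R,7E)-2,6-diethyl-4-methyldeca-1,4,7-triene | CC/C=C/[C@H](/C=C(\C)CC(CC)=C)CC | intermediate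
15 | butanal | CCCC=O | starting material
16 | (2R,4R,6E,8R,9E)-2,4,8-triethyl-4-hydroperoxy-6-methyldodeca-6,9-dienal | CC/C=C/[C@H](/C=C(\C)C[C@@](OO)(CC)C[C@@H](CC)C=O)CC | intermediate
17 | (3RS,4R,6R)-4,6-diethyl-6-[(2E,4R,5E)-4-ethyl-2-methylocta-2,5-dien-1-yl]-1,2-dioxan-3-ol | CC/C=C/[C@H](/C=C(\C)C[C@@]1(CC)C[C@@H](CC)C(O)OO1)CC | intermediate
18 | (3RS,4R,6R)-4,6-diethyl-6-[(2E,4R,5E)-4-ethyl-2-methylocta-2,5-dien-1-yl]-3-methoxy-1,2-dioxane | CC/C=C/[C@H](/C=C(\C)C[C@@]1(CC)C[C@@H](CC)C(OC)OO1)CC | intermediate
19 | methyl 2-[(3R,4R,6R)-4,6-diethyl-6-[(2E,4R,5E)-4-ethyl-2-methylocta-2,5-dien-1-yl]-1,2-dioxan-3-yl]acetate | CC/C=C/[C@H](/C=C(\C)C[C@@]1(CC)C[C@@H](CC)[C@@H](CC(=O)OC)OO1)CC | target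

Total step count: 9. Longest linear sequence: 7 steps (1, 2, 3, 6, 7, 8, 9).

Steps most likely to fail

Step 7 (Proposed new method). What may go wrong: O2 intercepts the enamine radical cation or free butanal before the carbon–carbon bond forms (α-oxygenation, peracid formation, epoxidation of 14), or the peroxyl-radical chain does not propagate. The fallback uses known chemistry, sets out from 14 and returns at 18; it makes the two bonds in separate operations under auxiliary control. N-Acylation of (4S)-4-benzyl-1,3-oxazolidin-2-one with 2-bromobutanoyl bromide gives the bromo imide (4S)-4-benzyl-3-(2-bromobutanoyl)-1,3-oxazolidin-2-one F1. Lewis-acid-promoted atom-transfer radical addition of F1 to 14 (Yb(OTf)3, Et3B with a trace of O2, CH2Cl2/THF, −78 °C), with the chelated radical attacked anti to the benzyl group, should give the tertiary bromide F2 with C4 as R. Silver-assisted perhydrolysis (AgOTf, anhydrous H2O2 in Et2O, −40 °C, cold and with a large excess of H2O2 to outrun lactonisation) should give the tertiary hydroperoxide F3. This is capped with 2-methoxypropene and PPTS as the 2-methoxyprop-2-yl peroxyketal F4. LiBH4 then removes the auxiliary to give the primary alcohol F5, Dess–Martin oxidation gives the aldehyde F6, and PPTS in MeOH unmasks the hydroperoxide and closes the ring to 18. C6 remains uncontrolled on this path as well.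

Step 9. What may go wrong: the Lewis acid ionises the tertiary C6–O1 bond or cleaves the ring in competition with ionisation at C3, or axial selectivity erodes with the very reactive ketene acetal. The fallback sets out from 17 and returns at 19. The lactol is opened by Wittig olefination with methyl (triphenylphosphoranylidene)acetate (CH2Cl2, rt) to the γ-hydroperoxy enoate methyl (2E,4R,6R,8E,10R,11E)-4,6,10-triethyl-6-hydroperoxy-8-methyltetradeca-2,8,11-trienoate F7. Base-mediated 6-exo oxa-Michael addition (Et2NH, CF3CH2OH, rt) then closes it to 19. The facial selectivity at C3 on this path is not secured by a conformational lock, so any C3 epimer would be removed in the same HPLC separation as the C6 epimer.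

Step 6. What may go wrong: α-substitution competes with γ-substitution, and for this pseudo-symmetric allyl unit the α-product is the enantiomer, so the enantiopurity of 14 erodes; partial loss of alkene geometry is a second risk. The fallback sets out from 15 and from 1 (through Grignard reagent 3) and returns at 14. The stereocenter is set by organo-SOMO α-vinylation of butanal with potassium (E)-but-1-enyltrifluoroborate under the same imidazolidinone ((NH4)2Ce(NO3)6, NaHCO3, DME, −50 °C, Si-face attack), giving the aldehyde (2R,3E)-2-ethylhex-3-enal F8. This is trapped at once by Wittig reaction with ethyl 2-(triphenylphosphoranylidene)propanoate to the enoate ethyl (2E,4R,5E)-4-ethyl-2-methylocta-2,5-dienoate F9. DIBAL reduction gives the allylic alcohol (2E,4R,5E)-4-ethyl-2-methylocta-2,5-dien-1-ol F10, the Appel reaction (CBr4, PPh3) gives the allylic bromide (2E,4R,5E)-1-bromo-4-ethyl-2-methylocta-2,5-diene F11, and coupling with 3 under Li2CuCl4 catalysis (THF, −20 °C) gives 14.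

Further compounds
F1 | step 7 | (4S)-4-benzyl-3-(2-bromobutanoyl)-1,3-oxazolidin-2-one | CCC(Br)C(=O)N1[C@@H](Cc2ccccc2)COC1=O
F2 | step 7 | (4S)-4-benzyl-3-[(2R,6E,8R,9E)-4-bromo-2,4,8-triethyl-6-methyldodeca-6,9-dienoyl]-1,3-oxazolidin-2-one | CC/C=C/[C@H](/C=C(\C)CC(Br)(CC)C[C@@H](CC)C(=O)N1[C@@H](Cc2ccccc2)COC1=O)CC
F3 | step 7 | (4S)-4-benzyl-3-[(2R,6E,8R,9E)-2,4,8-triethyl-4-hydroperoxy-6-methyldodeca-6,9-dienoyl]-1,3-oxazolidin-2-one | CC/C=C/[C@H](/C=C(\C)CC(OO)(CC)C[C@@H](CC)C(=O)N1[C@@H](Cc2ccccc2)COC1=O)CC
F4 | step 7 | (4S)-4-benzyl-3-[(2R,6E,8R,9E)-2,4,8-triethyl-4-[(2-methoxypropan-2-yl)peroxy]-6-methyldodeca-6,9-dienoyl]-1,3-oxazolidin-2-one | CC/C=C/[C@H](/C=C(\C)CC(OOC(C)(C)OC)(CC)C[C@@H](CC)C(=O)N1[C@@H](Cc2ccccc2)COC1=O)CC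
F5 | step 7 | (2R,6E,8R,9E)-2,4,8-triethyl-4-[(2-methoxypropan-2-yl)peroxy]-6-methyldodeca-6,9-dien-1-ol | CC/C=C/[C@H](/C=C(\C)CC(OOC(C)(C)OC)(CC)C[C@@H](CC)CO)CC
F6 | step 7 | (2R,6E,8R,9E)-2,4,8-triethyl-4-[(2-methoxypropan-2-yl)peroxy]-6-methyldodeca-6,9-dienal | CC/C=C/[C@H](/C=C(\C)CC(OOC(C)(C)OC)(CC)C[C@@H](CC)C=O)CC
F7 | step 9 | methyl (2E,4R,6R,8E,10R,11E)-4,6,10-triethyl-6-hydroperoxy-8-methyltetradeca-2,8,11-trienoate | CC/C=C/[C@H](/C=C(\C)C[C@@](OO)(CC)C[C@@H](CC)/C=C/C(=O)OC)CC
F8 | step 6 | (2R,3E)-2-ethylhex-3-enal | CC/C=C/[C@H](C=O)CC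
F9 | step 6 | ethyl (2E,4R,5E)-4-ethyl-2-methylocta-2,5-dienoate | CC/C=C/[C@H](/C=C(\C)C(=O)OCC)CC
F10 | step 6 | (2E,4R,5E)-4-ethyl-2-methylocta-2,5-dien-1-ol | CC/C=C/[C@H](/C=C(\C)CO)CC
F11 | step 6 | (2E,4R,5E)-1-bromo-4-ethyl-2-methylocta-2,5-diene | CC/C=C/[C@H](/C=C(\C)CBr)CC
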